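**Plan**

- Ring numbering: C1 ketone, C2 =CH, C3 methyl enol ether carbon, C4 aryloxy/methoxy ketal carbon, C5 CH2, C6 allyl-bearing CH.
- Retrosynthesis: the C3 O–CH3 bond is cut first (back to the cyclohexane-1,3-dione), then ring bonds C2–C3 and C4–C5 together. This leaves methyl (aryloxy)(methoxy)acetate (C3–C4) and 3-methylenehex-5-en-2-one (C5–C6–C1–C2). The acetate is cut at the aryl O–acetal C bond, the phenol at its aryl–allyl bond, the enone at its methylene.
- Enabling feature: C1 and C3 are a 1,3-dioxygenated pair (a β-diketone with C3 as enol ether), and C4, alpha to C3, carries only oxygen and carbon. C3–C4 is therefore an α,α-dioxygenated acetate with one acidic C–H, and C5–C6–C1–C2 is an α-methylene methyl ketone.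
- Forward: the two fragments are made separately (four and two steps). The cyclohexane ring, the only ring made, then closes in one flask by Michael addition (C4–C5) followed by Claisen acylation (C2–C3). The arene is bought.
- Stereochemistry: C4 forms as a racemate in the annulation and the (4R) antipode is taken by chromatography on a chiral phase at the end. C6 is settled by base equilibration to the 4,6-cis isomer.

Key step: step 7

Assumption: the 4,6-cis isomer (aryloxy and allyl on the same ring face, as in the target) is taken to be the more stable C6 epimer, because it can place both the allyl group and the bulky ortho-substituted aryloxy group pseudo-equatorial on the cyclohexenone half-chair.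

**Route**

Step 1
Reactants: 1 3,4-dimethoxyphenol; 2 allyl bromide
Product: 3 4-(allyloxy)-1,2-dimethoxybenzene
Conditions: K2CO3, acetone, reflux
Reagents that add atoms: none
Why: Williamson ether synthesis, in which the phenoxide formed by K2CO3 displaces bromide from the unhindered allylic halide at oxygen.

Step 2
Reactants: 3 4-(allyloxy)-1,2-dimethoxybenzene
Product: 5 2-allyl-4,5-dimethoxyphenol, via 6-allyl-3,4-dimethoxycyclohexa-2,4-dien-1-one 4 (not isolated)
Conditions: PhNEt2, 190 °C
Reagents that add atoms: none
Why: Aromatic Claisen rearrangement, in which the [3,3] shift should go to the ortho carbon para to the neighbouring methoxy group and not to the one flanked by it, after which dienone 4 tautomerises to the phenol.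

Step 3
Reactants: 6 methyl methoxyacetate
Product: 7 methyl 2-bromo-2-methoxyacetate (racemic)
Conditions: NBS, AIBN (cat.), PhCF3, reflux; filtration, distillation
Reagents that add atoms: N-bromosuccinimide, O=C1CCC(=O)N1Br
Why: Wohl–Ziegler-type radical bromination, selective for the captodative C–H flanked by the ether oxygen and the ester.

Step 4
Reactants: 5 2-allyl-4,5-dimethoxyphenol; 7 methyl 2-bromo-2-methoxyacetate
Product: 9 methyl 2-(2-allyl-4,5-dimethoxyphenoxy)-2-methoxyacetate (racemic), via sodium 2-allyl-4,5-dimethoxyphenoxide 8 (not isolated)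
Conditions: NaH, THF, 0 °C; then 7, 0 °C → rt
Reagents that add atoms: none
Why: Williamson-type O-alkylation of phenoxide 8 with an α-halo ether, whose bromide is activated by the adjacent oxygen, under acid-free conditions that keep the mixed acetal intact.

Step 5
Reactants: 10 ethyl acetoacetate; 2 allyl bromide
Product: 11 ethyl 2-acetylpent-4-enoate (ethyl 2-allylacetoacetate; racemic)
Conditions: K2CO3, acetone, reflux (10 in slight excess)
Reagents that add atoms: none
Why: Acetoacetic ester alkylation, in which the stabilised enolate is C-allylated by SN2 displacement and excess 10 limits double alkylation.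

Step 6
Reactants: 11 ethyl 2-acetylpent-4-enoate
Product: 14 3-methylenehex-5-en-2-one, via potassium 2-acetylpent-4-enoate 12 (not isolated), via 2-acetyl-2-[(dimethylamino)methyl]pent-4-enoic acid 13 (not isolated)
Conditions: KOH, H2O, 0 °C → rt; then Me2NH·HCl, 37% aq. CH2O, rt → 50 °C; pentane extraction, distillation over hydroquinone, stored cold and used fresh
Reagents that add atoms: formaldehyde, C=O
Why: Saponification followed by decarboxylative Mannich methylenation, in which carboxylate 12 is aminomethylated at its α-carbon and Mannich base 13 loses CO2 and dimethylamine, so the double bond can only form at the new methylene carbon.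

Step 7
Reactants: 9 methyl 2-(2-allyl-4,5-dimethoxyphenoxy)-2-methoxyacetate; 14 3-methylenehex-5-en-2-one
Product: 17 6-allyl-4-(2-allyl-4,5-dimethoxyphenoxy)-4-methoxycyclohexane-1,3-dione (racemic at C4; both C6 epimers), via lithium 2-(2-allyl-4,5-dimethoxyphenoxy)-1,2-dimethoxyethen-1-olate 15 (not isolated), via lithium 3-allyl-5-(2-allyl-4,5-dimethoxyphenoxy)-5,6-dimethoxy-6-oxohex-2-en-2-olate 16 (not isolated)
Conditions: LiN(iPr)2 (1.05 equiv), THF, −78 °C; 14 added slowly, −78 °C; t-BuOH (0.2 equiv), −78 °C → rt; cold dilute HCl to pH 4; crude dione used directly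
Reagents that add atoms: none
Why: LiN(iPr)2 removes the only acidic proton of 9, and the tetra-oxygenated enolate 15 adds in a conjugate sense to the unsubstituted methylene carbon of 14 to forge C4–C5 and give ketone enolate 16; tert-butanol shuttles a proton from the methyl group to C6, and the methyl-ketone enolate then acylates on the ester carbonyl (C2–C3) with loss of methoxide, which at once deprotonates the 1,3-dione and makes the sequence irreversible. The closest known reaction type is the Michael–Claisen (Michael–Dieckmann) annulation of ester enolates with enones that delivers cyclohexane-1,3-diones. The six-membered ring closes by a 6-(enolendo)-exo-trig attack of enolate carbon C2 on the ester carbonyl. C4 arises from a flat achiral enolate and an achiral acceptor, so it forms as a racemate that step 10 resolves, and C6 arises by unselective protonation of 16 and is corrected in step 9. The step needs 1,4- over 1,2-addition and the bond order C4–C5 before C2–C3: the hindered, fully substituted donor and the open 1,1-disubstituted terminus of the acceptor favour conjugate addition (any aldolate reverts on warming), 9 has no second acidic site, and closure from C6 would give only a strained four-membered ring.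

Step 8
Reactants: 17 6-allyl-4-(2-allyl-4,5-dimethoxyphenoxy)-4-methoxycyclohexane-1,3-dione
Product: 18 6-allyl-4-(2-allyl-4,5-dimethoxyphenoxy)-3,4-dimethoxycyclohex-2-en-1-one (racemic at C4; both C6 epimers)
Conditions: Me3SiCHN2, PhMe–MeOH, 0 °C
Reagents that add atoms: trimethylsilyldiazomethane, C[Si](C)(C)C=[N+]=[N-]
Why: O-methylation of a vinylogous acid with a diazoalkane, in which the enol proton should reside mainly on O3 (enolising C3 removes the dipole-opposed α,α-dialkoxy ketone), so proton transfer to the diazo carbon and collapse of the ion pair at that oxygen should give the 3-methoxy enone under neutral conditions that spare the ketal and the alkenes.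

Step 9
Reactants: 18 6-allyl-4-(2-allyl-4,5-dimethoxyphenoxy)-3,4-dimethoxycyclohex-2-en-1-one (epimer mixture)
Product: 19 rac-(4R,6S)-6-allyl-4-(2-allyl-4,5-dimethoxyphenoxy)-3,4-dimethoxycyclohex-2-en-1-one (4,6-cis racemate)
Conditions: NaOMe (0.2 equiv), MeOH, rt; NH4Cl quench; SiO2 chromatography, minor epimer returned to the equilibration
Reagents that add atoms: none
Why: Thermodynamic epimerisation through the C6 enolate, in which catalytic methoxide reversibly deprotonates the only enolisable stereocentre so that the allyl group should settle pseudo-equatorial and cis to the aryloxy group, while methoxide exchange at C3 is degenerate and the quaternary C4 cannot epimerise.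

Step 10
Reactants: 19 rac-(4R,6S)-6-allyl-4-(2-allyl-4,5-dimethoxyphenoxy)-3,4-dimethoxycyclohex-2-en-1-one
Product: 20 (4R,6S)-6-allyl-4-(2-allyl-4,5-dimethoxyphenoxy)-3,4-dimethoxycyclohex-2-en-1-one (target)
Conditions: preparative SFC, amylose tris(3,5-dimethylphenylcarbamate) phase, CO2–MeOH, 35 °C
Reagents that add atoms: none
Why: Resolution by chromatography on a chiral stationary phase, in which the enantiomers of the neutral, configurationally stable racemate should form diastereomeric adsorbates of different retention, the (4R,6S) antipode being assigned by circular dichroism against calculation.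

**Compound list**

1 | 3,4-dimethoxyphenol | COc1ccc(O)cc1OC | starting material
2 | allyl bromide | C=CCBr | starting material
3 | 4-(allyloxy)-1,2-dimethoxybenzene | C=CCOc1ccc(OC)c(OC)c1 | intermediate
4 | 6-allyl-3,4-dimethoxycyclohexa-2,4-dien-1-one (racemic) | O=C1C=C(OC)C(OC)=CC1CC=C | intermediate (not isolated)
5 | 2-allyl-4,5-dimethoxyphenol | C=CCc1cc(OC)c(OC)cc1O | intermediate
6 | methyl methoxyacetate | COCC(=O)OC | starting material
7 | methyl 2-bromo-2-methoxyacetate (racemic) | COC(Br)C(=O)OC | intermediate
8 | sodium 2-allyl-4,5-dimethoxyphenoxide | [Na+].C=CCc1cc(OC)c(OC)cc1[O-] | intermediate (not isolated)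
9 | methyl 2-(2-allyl-4,5-dimethoxyphenoxy)-2-methoxyacetate (racemic) | C=CCc1cc(OC)c(OC)cc1OC(OC)C(=O)OC | intermediate
10 | ethyl acetoacetate | CCOC(=O)CC(C)=O | starting material
11 | ethyl 2-acetylpent-4-enoate (racemic) | C=CCC(C(C)=O)C(=O)OCC | intermediate
12 | potassium 2-acetylpent-4-enoate (racemic) | [K+].C=CCC(C(C)=O)C([O-])=O | intermediate (not isolated)
13 | 2-acetyl-2-[(dimethylamino)methyl]pent-4-enoic acid (racemic) | C=CCC(CN(C)C)(C(C)=O)C(=O)O | intermediate (not isolated)
14 | 3-methylenehex-5-en-2-one | CC(=O)C(=C)CC=C | intermediate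
15 | lithium 2-(2-allyl-4,5-dimethoxyphenoxy)-1,2-dimethoxyethen-1-olate | [Li+].C=CCc1cc(OC)c(OC)cc1OC(OC)=C([O-])OC | intermediate (not isolated)
16 | lithium 3-allyl-5-(2-allyl-4,5-dimethoxyphenoxy)-5,6-dimethoxy-6-oxohex-2-en-2-olate (racemic) | [Li+].C=CCC(CC(OC)(Oc1cc(OC)c(OC)cc1CC=C)C(=O)OC)=C(C)[O-] | intermediate (not isolated)
17 | 6-allyl-4-(2-allyl-4,5-dimethoxyphenoxy)-4-methoxycyclohexane-1,3-dione (racemic at C4, both C6 epimers) | C=CCc1cc(OC)c(OC)cc1OC1(OC)CC(CC=C)C(=O)CC1=O | intermediate
18 | 6-allyl-4-(2-allyl-4,5-dimethoxyphenoxy)-3,4-dimethoxycyclohex-2-en-1-one (racemic at C4, both C6 epimers) | C=CCc1cc(OC)c(OC)cc1OC1(OC)CC(CC=C)C(=O)C=C1OC | intermediate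
19 | rac-(4R,6S)-6-allyl-4-(2-allyl-4,5-dimethoxyphenoxy)-3,4-dimethoxycyclohex-2-en-1-one (racemate, relative configuration drawn) | C=CCc1cc(OC)c(OC)cc1O[C@]1(OC)C[C@H](CC=C)C(=O)C=C1OC | intermediate
20 | (4R,6S)-6-allyl-4-(2-allyl-4,5-dimethoxyphenoxy)-3,4-dimethoxycyclohex-2-en-1-one | C=CCc1cc(OC)c(OC)cc1O[C@]1(OC)C[C@H](CC=C)C(=O)C=C1OC | target

**Step count and risks**

Total steps: 10. Longest linear sequence: 7 steps (steps 1, 2, 4, 7, 8, 9, 10).

Steps most likely to fail:

1. Step 7. The tetra-oxygenated enolate may be lost by self-condensation or fragmentation before it meets the enone, the enone may oligomerise anionically, or the sequence may stall at the open-chain adduct because the enolate does not transpose to the methyl side.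
Fallback, from 9 back to 17: the two bonds are made in separate operations. Ester 9 is enolised with LiN(iPr)2 in the presence of Me3SiCl (THF, −78 °C) and trapped as the silyl ketene acetal 1-(2-allyl-4,5-dimethoxyphenoxy)-1,2-dimethoxy-2-(trimethylsilyloxy)ethene F1. Its Mukaiyama–Michael addition to 14 (MeCN, rt, catalytic LiClO4 if the uncatalysed addition is slow) should give the enol silane methyl 4-allyl-2-(2-allyl-4,5-dimethoxyphenoxy)-2-methoxy-5-(trimethylsilyloxy)hex-4-enoate F2. A pH 5 aqueous work-up should free the keto ester methyl 4-acetyl-2-(2-allyl-4,5-dimethoxyphenoxy)-2-methoxyhept-6-enoate F3, which is cyclised with KOtBu in THF (0 °C → rt, Dieckmann-type acylation) to dione 17.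

2. Step 8. Methylation may take place at the wrong enol oxygen (O1), since the two oxygens of the dione differ only in the neighbouring ketal and in steric access.
Fallback, from 17 back to 17: selectivity is replaced by separation and recycling. The two enol ethers are separated on silica, and the regioisomer 4-allyl-6-(2-allyl-4,5-dimethoxyphenoxy)-3,6-dimethoxycyclohex-2-en-1-one F4 is hydrolysed with aqueous LiOH in THF (addition–elimination of hydroxide at the methoxy-bearing carbon, then acidification to pH 4). This regenerates dione 17, which re-enters step 8.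

3. Step 9. The equilibrium may not lie far enough on the side of the 4,6-cis epimer, or prolonged exposure to base may open the ring by retro-Michael cleavage.
Fallback, from 18 back to 19: C6 is set kinetically instead of thermodynamically. Mixture 18 is deprotonated with LiN(SiMe3)2 in THF at −78 °C to lithium 2-allyl-4-(2-allyl-4,5-dimethoxyphenoxy)-4,5-dimethoxycyclohexa-1,5-dien-1-olate F5. The enolate is protonated at −78 °C with 2,6-di-tert-butyl-4-methylphenol, the proton arriving on the ring face opposite the bulky aryloxy group, so that the allyl group ends up cis to it, as in 19.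

Further compounds
F1 | step 7 | 1-(2-allyl-4,5-dimethoxyphenoxy)-1,2-dimethoxy-2-(trimethylsilyloxy)ethene | C=CCc1cc(OC)c(OC)cc1OC(OC)=C(OC)O[Si](C)(C)C
F2 | step 7 | methyl 4-allyl-2-(2-allyl-4,5-dimethoxyphenoxy)-2-methoxy-5-(trimethylsilyloxy)hex-4-enoate (racemic) | C=CCC(CC(OC)(Oc1cc(OC)c(OC)cc1CC=C)C(=O)OC)=C(C)O[Si](C)(C)C
F3 | step 7 | methyl 4-acetyl-2-(2-allyl-4,5-dimethoxyphenoxy)-2-methoxyhept-6-enoate (racemic, both diastereomers) | C=CCC(CC(OC)(Oc1cc(OC)c(OC)cc1CC=C)C(=O)OC)C(C)=O
F4 | step 8 | 4-allyl-6-(2-allyl-4,5-dimethoxyphenoxy)-3,6-dimethoxycyclohex-2-en-1-one (racemic, both C4 epimers) | C=CCc1cc(OC)c(OC)cc1OC1(OC)CC(CC=C)C(OC)=CC1=O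
F5 | step 9 | lithium 2-allyl-4-(2-allyl-4,5-dimethoxyphenoxy)-4,5-dimethoxycyclohexa-1,5-dien-1-olate (racemic) | [Li+].C=CCC1=C([O-])C=C(OC)C(OC)(Oc2cc(OC)c(OC)cc2CC=C)C1
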